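The data come from a simulation with made-up constants; the scatter is artificial.

I count in one unit, the starting complex charged, and I reckon the amounts in the argument as fractions of it.

| setting | green | teal | flask |
|---|---|---|---|
| starting complex | 0.50 M | 0.50 M | 0.50 M |
| incoming ligand | 0.60 M | 0.40 M | 0.600 M |
| temperature | 25 °C | 10 °C | 25 °C |
| remark | the very flask that is asked about, followed so far | run made earlier |  |
| time |  |  | 1.0 h |

- green (time / min: complex with one exchanged / %): 4.00: 47; 8.00: 53; 15.0: 58; 25.0: 62; 50.0: 71
- teal (time / min: complex with one exchanged / %): 0.333: 1; 0.667: 5; 1.00: 5; 2.00: 10; 3.00: 12

(each reading ± 1.5 percentage points)

- larch: at 1.0 h raise the temperature by 25 K, then wait 20 min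
- birch: at 1.0 h take out 90 % of the complex with one exchanged then present, then wait 20 min
- ash: change nothing and wait 20 min more
- maple: at 1.0 h add incoming ligand, 100 % of the amount charged, then wait 20 min

- what is taken out of complex with one exchanged is counted as made
- the analysis behind the earlier runs scatters by 1.5 percentage points, standard deviation
- additions bring no volume worth counting

1. complex with one exchanged, in percent of the starting complex first charged, at 1.0 h
2. what to do for the largest gain in complex with one exchanged; "none" if nothing gains more than 2 percentage points (larch / birch / ash / maple / none)
3. complex with one exchanged present, with what was taken out counted in, in percent of the starting complex first charged, after birch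
4. complex with one exchanged present, with what was taken out counted in, in percent of the starting complex first charged, after ash

In this unit the flask holds 1.20 of incoming ligand. This ratio, the equivalents of incoming ligand per starting complex, folds the charges into one number: one ligand for each unit, and a surplus of 0.200. A complex with one exchanged may take a second ligand. Once starting complex is gone, each unit holds one or two exchanged, so the share with one exchanged is two less the ligand taken up per unit. With the ligand used up, this flask would read 80.0 %.

Is one number enough? No. The green run climbs 32.6 times more slowly between its last two readings than over its first 4.00 min. Yet starting complex left times ligand left, counted for one exchange, falls by a factor of 8.44 from the start to the last reading, which is less. So I suspect a second exchange or a way back, and I take the pace from the readings. A straight line through the last two green readings reaches 74.6 % at 1.0 h, and I commit to just under that. Maple would lift the equivalents to 2.40, enough for two exchanges per unit, so I rule it out.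

The forecast says 73 % now, 76 % after ash, and birch as best with 91 %, “assuming the product itself is the inhibitor rather than the released ligand”.

The flask gives 75.4 % now, 78.6 % after ash and 85.5 % after birch. Its best is larch, gaining 20 percentage points against 10 points for birch, while maple changes it by −37 points.

    complex with one exchanged + incoming ligand ⇌ leaving ligand + complex with two exchanged (K = 3.40, k = 0.00410 /M/s, Ea = 48.0 kJ/mol, ΔH = −74.0 kJ/mol)
    starting complex + incoming ligand → leaving ligand + complex with one exchanged (k = 0.00920 /M/s, Ea = 59.0 kJ/mol)
    (constants at 25 °C)

A neighbour flask charged with 0.30 M of starting complex stands at 2.00 equivalents and keeps 24 % of its ligand, so the count gives 48.3 %, and it holds 48.0 %. The flask itself is not at rest at 1.0 h, with starting complex at 5.97 % and complex with two exchanged at 18.7 %. At 600 min starting complex stands at 0 % and ligand at 4.70 % of its charge, so the count gives 85.6 %. Ten times the time still adds 10 points to complex with one exchanged, which then stands at 85.6 %, with complex with two exchanged down to 14.4 %.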